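Amounts first: teal holds 20 mM of starting material and 6.00 mM of protic impurity, as elm and ash did, at a free catalyst loading of 7.5 mol% against their 7 mol% and 10 mol%; ochre drops to 5 mol%.

all flasks: starting material 20 mM

|  | second substrate | reagent | protic impurity | free catalyst | remark | time |
|---|---|---|---|---|---|---|
| elm | 0.50 equiv | 2 equiv | 6 mM | 7 mol% | run made earlier |  |
| ash | 0.50 equiv | 2 equiv | 6 mM | 10 mol% | run made earlier |  |
| teal | 0.500 equiv | 2.00 equiv | 6.00 mM | 7.5 mol% |  | 20 h |
| ochre | 0.500 equiv | 2.00 equiv | 6.00 mM | 5 mol% |  | 20 h |

| run | time / h | target / % | catalyst intermediate A / % | starting material / % |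
|---|---|---|---|---|
| elm | 0.833 | 20 | 2 | 66 |
| elm | 2.00 | 39 | 6 | 41 |
| elm | 4.00 | 67 | 5 | 10 |
| elm | 10.0 | 83 | 0 | 0 |
| ash | 0.833 | 28 | 10 | 59 |
| ash | 2.00 | 56 | 5 | 28 |
| ash | 4.00 | 80 | 0 | 2 |
| ash | 10.0 | 84 | 0 | 1 |

(scatter of a reading: 2 percentage points)

- the numbers in the tables scatter with a standard deviation of 2 percentage points

- which of these there is most of at the end, counted by the starting material in it, teal (catalyst intermediate A / starting material / target)
- which of these there is most of at the end, counted by the starting material in it, ochre (catalyst intermediate A / starting material / target)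
- final amount of the leader among these, as a percentage of the starting material charged, in teal
- final amount of the leader among these, as a percentage of the starting material charged, in ochre

I drew teal's curve by scaling time inversely with loading. Target's starting slope, as a fraction of the charge, came to 0.257 h⁻¹ from elm and 0.252 h⁻¹ from ash. Elm's target met its starting material near 2.00 h, which put teal's crossing at 1.87 h. On a log scale, elm's starting material fell one power of ten by 4.00 h, and ash's log-interpolated time for that fall was 2.78 h. Scaled to teal, these give a knee at 3.73 h and 3.71 h; ochre's knee falls near 5.60 h, earlier than 20 h.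

Then comes the level. Elm and ash ended at 83% and 84% target, leaving on average 3.30 mM outside it. Neither elm nor ash varied the protic impurity, so it was only my guess that it carries the loss, and I took the leak ratio, millimoles of starting material ending outside the target per millimole of protic impurity charged: 0.550. That gave a level of 83.5% for teal and ochre alike.

The forecast named target in both flasks, at 83% (79% to 87%) in teal and 81% (68% to 86%) in ochre, holding that “the rate scales approximately with catalyst”. For ochre, my level stood 2.5 points higher.

Target led, with 83.1% in teal and 78.5% in ochre, so the leak ratio was 0.563 in teal and a larger 0.717 in ochre.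

    starting material + free catalyst ⇌ catalyst intermediate A (K = 6700 M⁻¹, k = 33.0 M⁻¹ min⁻¹)
    reagent + catalyst intermediate A → free catalyst + target (k = 2.00 M⁻¹ min⁻¹)
    second substrate + free catalyst ⇌ catalyst intermediate B (K = 220 M⁻¹, k = 11.0 M⁻¹ min⁻¹)
    reagent + catalyst intermediate B → free catalyst + second product (k = 1.00 M⁻¹ min⁻¹)
    starting material + protic impurity → quenched substrate (k = 0.330 M⁻¹ min⁻¹)
    2 starting material → self-condensation product (k = 0.00740 M⁻¹ min⁻¹)

In teal, half the turnover of starting material with free catalyst was done by 1.57 h and >99.9% by 10.0 h, when target stood at 83.0%. With starting material then at 0.00539%, second substrate fell from 32.5% to 6.41% of its charge by 20.0 h, while target held at 83.1%. In the neighbour flask, which is teal with 3.6 mM of protic impurity, my leak ratio gives 90.1% target. The flask gave 88.4%, a leak ratio of 0.644.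

The numbers in the tables were generated by integration for substances that don't exist; noise was put on by code.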